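## Analysis of the target

The target is a C25 diol with a 5-8-6-6 carbon skeleton. Numbering used throughout: C1 is the methyl-bearing olefinic carbon and C2 its partner; ring A (cyclopentane) is C2, C3, C4 (carbinol), C5 (methyl), C6; ring B (cyclooctene) is C1, C2, C6, C7 (carbinol), C8 (quaternary, methyl), C17, C18, C19; ring C (cyclohexane) is C8, C9, C10, C11 (quaternary, methyl), C16, C17; ring D is C11 to C16 with the geminal methyl pair on C14. There are eight stereocentres (4R, 5R, 6S, 7R, 8S, 11S, 16S, 17S in this numbering) and one tetrasubstituted Z olefin, C1=C2, endocyclic in ring B and exocyclic to ring A. Rings C and D are trans-fused (11-methyl β, H16 α); the C8 methyl is α, so it is cis to H16 and trans to H17, and ring B is attached to ring C through two trans bonds. O7 and H6 are β, and on ring A the hydrogens at C5 and C6 and the C4 hydroxyl all lie on one face, with the C5 methyl trans to the hydroxyl. Sensitive points are the tetrasubstituted olefin (migration under acid, over-reduction), C5 whenever C4 is a ketone, and the hindered C7 carbinol next to a quaternary carbon. The difficulty lies in the eight-membered ring, the ring quaternary carbons C8 and C11, and the continuous C4–C8 stereo array that must match the decalin. The strategy rests on ring C: C8 (methyl plus one-carbon branch C7) and its neighbour C17 (hydrogen plus one-carbon branch C18) are the two olefinic carbons of a citraconic unit, and C9, C10, C11, C16 with ring D are a 1-vinylcyclohexene, so ring C is a Diels–Alder adduct.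

## Retrosynthetic reasoning

C5–H and C6–H. Target 27 is traced to dienediol 26. On ring A the C4 hydroxyl and the hydrogens at C5 and C6 are all syn, which is the outcome of a hydroxyl-directed syn hydrogenation of a C5=C6 olefin. The forward step must reduce this olefin and spare C1=C2.

C4–O. Diol 26 comes from silyl ether 25, and 25 from dienone 24 by a reagent-controlled CBS reduction. Setting C4 by the catalyst, and not by the ring, makes the later delivery of hydrogen to C5 and C6 independent of the conformation of ring B.

Rings A and B. Dienone 24 is a 4-alkylidenecyclopent-2-enone fused to an eight-membered ring. Cutting C2–C6, C3–C4 and C4–C5 in one carbonylative [2+2+1] operation (allenic Pauson–Khand reaction) gives allenyne 23. This is the only single operation that forms both rings and the tetrasubstituted olefin with its geometry fixed by the ring, and it creates no stereocentre.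

The allene. The 1,1-disubstituted allene of 23 is cut at C19–C1 in an SN2′ sense, giving alkylborane 22 (from terminal olefin 19 by hydroboration) and phosphate 21 (from alcohol 20). Olefin 19 goes back through aldehyde 18 and alcohol 17 to ester 16, so C19 is one Wittig carbon and C18 is the former anhydride carbonyl.

C7. Silyl ether 16 comes from propargylic alcohol 15, and 15 from ynone 14 by CBS reduction, which sets C7 by reagent control next to the quaternary C8. The ynone is cut at C6–C7 into propyne 12 and acid chloride 13, made from hemiester 11. The free C7 acid of 11 is thus used directly as the acylating carbon.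

C11 methyl. Hemiester 11 is traced to cyclopropane 10 (hydrogenolysis of the less hindered C10–CH2 bond) and 10 to olefin 9 (Simmons–Smith cyclopropanation). The stereocentre is set in a concerted, face-selective addition and not by a radical or cationic step at a ring fusion.

C17 and the enantiomer. Trans-hemiester 9 is the C17 epimer of cis-hemiester 8, which is the product of opening anhydride 6 with menthol 7 at the less hindered C18 carbonyl. The opening differentiates C7 from C18 and resolves the racemate in the same operation; C17 is then corrected through its ester.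

Ring C (key disconnection). Anhydride 6 is cut at C8–C9 and C16–C17 into diene 4 and citraconic anhydride 5. This is chosen because one cycloaddition makes ring C, the quaternary C8 and its neighbour C17, and places the C8 methyl cis to H16 from two simple components.

The diene. Diene 4 comes from carbinol 3 by dehydration, and 3 from ketone 1 and vinyl Grignard reagent 2. The symmetry of 1 means only one conjugated diene can form.

## Alternatives that were turned down

Alternative 1: Ring B is disconnected at C6–C7. In the forward step a Lewis acid activates a C7 aldehyde, C6 of an allylic silane unit on ring A attacks it anti to silicon, and the olefin moves to C1=C2 as silicon leaves (transposing Hosomi–Sakurai cyclisation), giving the C4 silyl ether of the target A1. In its favour, one step closes ring B, sets C6 and C7 and delivers the tetrasubstituted olefin, and no late hydrogenation next to C1=C2 is needed; on this point it is stronger than the chosen route. Against it, the cyclisation substrate needs a configurationally defined quaternary carbon C1 bearing silicon, methyl and C19, since the C6 configuration is relayed from it. The closure is an eight-membered ring onto a neopentyl aldehyde, where protodesilylation competes and the C7 configuration depends on a medium-ring transition state that cannot be predicted with confidence. It also needs separate enantioselective syntheses of a ring A piece and of the decalin before the fragments are joined. The chosen route offers instead a core built from three simple components by a cycloaddition with predictable selectivity, and carbinols set by catalyst control.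

Alternative 2: Ring C is disconnected at C8–C17. A single-electron donor of trivalent titanium opens a C7–C8 epoxide to the tertiary C8 radical, which adds 6-endo to C17 of a ring D alkylidene ketone; protonation of the titanium enolate at C16 gives the ketol with a C15 ketone A2. In its favour, a radical is well suited to forming the congested C8, the C7 oxygen is installed with it, and ring A arrives with C4, C5 and C6 in place, so it too avoids the late hydrogenation. Against it, three stereocentres (C8, C17, C16) arise from a planar radical and an enolate protonation, with no firm control of the trans ring fusion. The C15 ketone has to be removed afterwards. Ring B is still open in A2 and would have to be closed later through the tetrasubstituted olefin, and the substrate (rings A and D, epoxide, two ketals) is long to make. The chosen route fixes C8, C16 and C17 by a concerted cycloaddition and a thermodynamic epimerisation, in far fewer steps to the decalin, at the price of a carbonylative ring closure late in the sequence.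

Alternative 3: Bonds C2–C6 and C1–C19 are disconnected. Irradiation near 350 nm makes a 2-substituted cyclohexenone add a tethered alkyne across C6=C19, closing ring A and a cyclobutene, to give the pentacyclic photoadduct A3; cleavage of C6–C19 then expands the six-membered ring by two carbons to ring B. In its favour, the photochemical step is short, closes a five-membered ring reliably and creates C1=C2 early. Against it, opening a cyclobutene fused in this way gives a strained diene in the eight-membered ring. C6, made quaternary in A3, becomes trigonal again and must be reset together with C7 by later reductions. The β,γ-unsaturated ketone in A3 is open to secondary photoreactions. The alternative is comparable to the chosen route in step count to the tetracycle but weaker in stereocontrol at C6 and C7; the chosen route sets C7 before ring B exists and C6 by directed delivery from a defined carbinol.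

Key step: step 3

Remark on the chemistry: adduct 6 forms as the racemate, and its name and SMILES show the enantiomer carried on after step 4. β is the face of ring C that carries C7 on C8; α is the opposite face.

## Route

Step 1
Reactants: 1 4,4-dimethylcyclohexanone; 2 vinylmagnesium bromide
Product: 3 4,4-dimethyl-1-vinylcyclohexan-1-ol
Conditions: THF, 0 °C → rt; aq. NH4Cl
Reagents that add atoms: none
Why: Grignard 1,2-addition to an unhindered, symmetrical ketone; no stereocentre is formed.

Step 2
Reactants: 3 4,4-dimethyl-1-vinylcyclohexan-1-ol
Product: 4 4,4-dimethyl-1-vinylcyclohexene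
Conditions: methyl N-(triethylammoniosulfonyl)carbamate, benzene, 50 °C
Reagents that add atoms: none
Why: Syn elimination of the tertiary sulfamate ester (dehydration by an Ei mechanism); only ring β-hydrogens are available and the ring is symmetrical, so the conjugated diene is the single possible olefin.

Step 3
Reactants: 4 4,4-dimethyl-1-vinylcyclohexene; 5 citraconic anhydride
Product: 6 rac-(3aS,9aS,9bR)-3a,8,8-trimethyl-3a,4,6,7,8,9,9a,9b-octahydronaphtho[1,2-c]furan-1,3-dione (cis-anhydride; 8-methyl, H16 and H17 all α; C10=C11)
Conditions: toluene, 110 °C, sealed tube, 2,6-di-tert-butyl-4-methylphenol (cat.)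
Reagents that add atoms: none
Why: Thermal Diels–Alder reaction of a 1-vinylcycloalkene with a cyclic anhydride: a concerted, suprafacial–suprafacial [4+2] cycloaddition that forms C8–C9 and C16–C17 in one event and leaves the olefin at C10=C11. Ring C is closed by the cycloaddition itself, from the four diene carbons C9, C10, C11, C16 and the two dienophile carbons C8 and C17; ring D is already in the diene and the anhydride ring is carried through unchanged. C8 and C17 are fixed relative to each other by the cis geometry of the dienophile, so the C8 methyl is cis to H17 and C7 is cis to C18. C16 is set relative to them by the endo transition state (Alder rule): the ring carbon C15, the outside substituent of the s-cis diene, ends up cis to both carbonyl branches, so H16 is cis to the C8 methyl as the target requires. The step needs regioselectivity (C8 to C9): the methyl-bearing dienophile carbon is the more hindered one and carries the larger LUMO coefficient, so it should bond to the unsubstituted, most accessible diene terminus C9 and not to the ring carbon C16. It also needs endo selectivity, which cyclic anhydrides give because both carbonyl groups lie under the diene. Nothing in the step controls the absolute configuration, so 6 forms as the racemate; the enantiomer is secured in step 4 and the C17 configuration is corrected in step 5.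

Step 4
Reactants: 6 racemic cis-anhydride; 7 (1R,2S,5R)-menthol
Product: 8 cis-hemiester (C7 carboxylic acid on C8, C18 (1R,2S,5R)-menthyl ester on C17, both β; C10=C11)
Conditions: 7, n-BuLi, THF, −78 → 0 °C; aq. HCl; fractional crystallisation
Reagents that add atoms: none
Why: Alkoxide opening of a cyclic anhydride at the less hindered carbonyl C18 (C7 sits on the quaternary C8); the enantiopure alcohol turns the two enantiomers into diastereomers that should be separable by crystallisation (classical resolution), and the same step differentiates C7 from C18.

Step 5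
Reactants: 8 cis-hemiester
Product: 9 trans-hemiester (C17 epimer of 8: C18 ester α, H17 β)
Conditions: KOtBu (3 equiv), t-BuOH–THF, 50 °C; aq. HCl
Reagents that add atoms: none
Why: Thermodynamic epimerisation through the ester enolate at C17 (C8 is quaternary and cannot epimerise); the trans isomer places C7, C18 and the ring D bond all equatorial on the half-chair of ring C and should dominate at equilibrium.

Step 6
Reactants: 9 trans-hemiester
Product: 10 cyclopropane (CH2 bridging C10 and C11 on the β face; C7 acid, C18 menthyl ester)
Conditions: Et2Zn (4 equiv), CH2I2 (8 equiv), CH2Cl2, 0 °C → rt; aq. HCl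
Reagents that add atoms: diiodomethane, ICI
Why: Simmons–Smith cyclopropanation (diethylzinc variant), a concerted syn methylene transfer; the α face of C10=C11 is screened by the axial C8 methyl, while the β face carries only axial hydrogens and the zinc carboxylate formed from the C7 acid, which is itself an acyloxy(iodomethyl)zinc carbenoid held on that face, so the methylene should add from β and set C11.

Step 7
Reactants: 10 cyclopropane
Product: 11 saturated hemiester (11β-methyl, trans-fused rings C and D; C7 acid, C18 menthyl ester)
Conditions: H2 (4 atm), PtO2, AcOH, 50 °C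
Reagents that add atoms: none
Why: Hydrogenolysis of a cyclopropane at its least substituted bond, C10–CH2, which converts the bridging carbon into the C11 methyl with retention at C11; the ester, the acid and the saturated rings are inert.

Step 8
Reactants: 11 saturated hemiester; 12 propyne
Product: 14 ynone (C7 ketone bearing the prop-1-ynyl group C6≡C5–CH3; C18 menthyl ester), via acid chloride 13 (not isolated)
Conditions: (COCl)2, DMF (cat.), CH2Cl2, 0 °C → rt; evaporate; 12, PdCl2(PPh3)2 (cat.), CuI (cat.), Et3N, THF, rt
Reagents that add atoms: none
Why: Acyl Sonogashira coupling of an acid chloride with a terminal alkyne; the acid chloride has no α-hydrogen (no ketene), and the hindered ester is not touched.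

Step 9
Reactants: 14 ynone
Product: 15 propargylic alcohol (O7 β as in the target; 7S in this compound)
Conditions: (S)-1-methyl-3,3-diphenyltetrahydro-1H,3H-pyrrolo[1,2-c][1,3,2]oxazaborole (0.5 equiv), catecholborane, toluene, −78 → −40 °C; MeOH
Reagents that add atoms: none
Why: Corey–Bakshi–Shibata reduction; the tertiary alkyl group C8 is the large substituent and the slim propynyl group the small one, so the (S)-catalyst should deliver hydride to the face that gives the target configuration at C7 by reagent control.

Step 10
Reactants: 15 propargylic alcohol
Product: 16 C7 triethylsilyl ether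
Conditions: Et3SiOTf, 2,6-lutidine, CH2Cl2, −78 → 0 °C
Reagents that add atoms: triethylsilyl trifluoromethanesulfonate, CC[Si](CC)(CC)OS(=O)(=O)C(F)(F)F
Why: Silylation of a hindered secondary alcohol with a silyl triflate; protection prevents lactonisation onto C18 and oxidation of C7 in step 12.

Step 11
Reactants: 16 C7 triethylsilyl ether
Product: 17 primary alcohol (C18 CH2OH)
Conditions: i-Bu2AlH (3 equiv), CH2Cl2, −78 → 0 °C; aq. potassium sodium tartrate
Reagents that add atoms: none
Why: Hydride reduction of the ester to the primary alcohol with release of menthol; the internal alkyne and the silyl ether are inert to the aluminium hydride at this temperature.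

Step 12
Reactants: 17 primary alcohol
Product: 18 aldehyde (C18 CHO, equatorial on C17)
Conditions: 1,1,1-triacetoxy-1,1-dihydro-1,2-benziodoxol-3(1H)-one, CH2Cl2, 0 °C → rt
Reagents that add atoms: none
Why: Periodinane oxidation of a primary alcohol under near-neutral conditions; the aldehyde already has the more stable equatorial configuration at C17.

Step 13
Reactants: 18 aldehyde
Product: 19 terminal olefin (C17–C18H=C19H2)
Conditions: Ph3PCH3Br, KOtBu, THF, 0 °C → rt
Reagents that add atoms: methyltriphenylphosphonium bromide, C[P+](c1ccccc1)(c1ccccc1)c1ccccc1.[Br-]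
Why: Wittig methylenation, which works on α-branched aldehydes and introduces C19.

Step 14
Reactants: 20 but-2-yn-1-ol
Product: 21 but-2-yn-1-yl diethyl phosphate
Conditions: ClP(O)(OEt)2, pyridine, 4-(dimethylamino)pyridine (cat.), CH2Cl2, 0 °C → rt
Reagents that add atoms: diethyl chlorophosphate, CCOP(=O)(Cl)OCC
Why: Phosphorylation of a primary alcohol; it supplies C1, its methyl, C2 and C3 as a propargylic electrophile.

Step 15
Reactants: 19 terminal olefin; 21 but-2-yn-1-yl diethyl phosphate
Product: 23 allenyne (C19–C1(CH3)=C2=C3H2 allene, C5≡C6 alkyne, C7 silyl ether), via B-alkyl-9-borabicyclononane 22 (not isolated)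
Conditions: 9-borabicyclo[3.3.1]nonane dimer, THF, rt; then 21, CuOAc (10 mol %), KOtBu, THF, 40 °C
Reagents that add atoms: none
Why: Anti-Markovnikov hydroboration of the terminal olefin (this borane reacts with a terminal olefin much faster than with an internal alkyne), then γ-selective (SN2′) substitution of the propargylic phosphate by the alkyl group under monovalent copper catalysis, which gives the 1,1-disubstituted allene directly.

Step 16
Reactants: 23 allenyne
Product: 24 tetracyclic dienone (C4 ketone, C5=C6 and C1=C2 olefins, C7 silyl ether)
Conditions: [Rh(CO)2Cl]2 (10 mol %), CO (1 atm), toluene (0.005 M), 110 °C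
Reagents that add atoms: carbon monoxide, [C-]#[O+]
Why: Allenic Pauson–Khand reaction: monovalent rhodium couples the alkyne with the distal π-bond of the allene (C2=C3) to a rhodacycle, CO inserts and reductive elimination gives the 4-alkylidenecyclopentenone, closing ring A and the eight-membered ring B with C1=C2 held Z by the ring; the trans-disubstituted cyclohexane and the quaternary C8 in the tether hold the two π-systems close, and no stereocentre is created.

Step 17
Reactants: 24 tetracyclic dienone
Product: 25 dienol (4R carbinol, C7 silyl ether)
Conditions: (S)-1-methyl-3,3-diphenyltetrahydro-1H,3H-pyrrolo[1,2-c][1,3,2]oxazaborole (0.5 equiv), catecholborane, toluene, −78 °C; MeOH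
Reagents that add atoms: none
Why: Corey–Bakshi–Shibata 1,2-reduction of a 2-methylcyclopentenone; the methyl-substituted olefinic carbon C5 is the large group and the C3 methylene the small one, so the (S)-catalyst should give the 4R alcohol by reagent control.

Step 18
Reactants: 25 dienol
Product: 26 dienediol (free hydroxyls at C4 and C7)
Conditions: Bu4NF, THF, 0 °C → rt
Reagents that add atoms: none
Why: Fluoride cleavage of the triethylsilyl ether under non-acidic conditions, which the allylic carbinol tolerates.

Step 19
Reactants: 26 dienediol
Product: 27 target diol (4R,5R,6S,7R,8S,11S,16S,17S; C1=C2 Z)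
Conditions: H2 (1 atm), [Ir(cod)(PCy3)(py)]PF6 (5 mol %), CH2Cl2, 0 °C; stopped after 1 equiv H2
Reagents that add atoms: none
Why: Hydroxyl-directed homogeneous hydrogenation by a cationic monovalent iridium complex; the metal binds the allylic C4 hydroxyl (and the allylic C7 hydroxyl on the same face) and adds both hydrogens syn to C5=C6 from that face, so H5 and H6 become cis to O4, which sets C5 and C6. The homoallylic C1=C2 bond is more hindered and should react more slowly.

## Compound list

1 | 4,4-dimethylcyclohexanone | CC1(C)CCC(=O)CC1 | starting material
2 | vinylmagnesium bromide | C=C[Mg]Br | starting material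
3 | 4,4-dimethyl-1-vinylcyclohexan-1-ol | C=CC1(O)CCC(C)(C)CC1 | intermediate
4 | 4,4-dimethyl-1-vinylcyclohexene | C=CC1=CCC(C)(C)CC1 | intermediate
5 | citraconic anhydride (3-methylfuran-2,5-dione) | CC1=CC(=O)OC1=O | starting material
6 | rac-(3aS,9aS,9bR)-3a,8,8-trimethyl-3a,4,6,7,8,9,9a,9b-octahydronaphtho[1,2-c]furan-1,3-dione (racemate, drawn as the enantiomer carried on) | O1C(=O)[C@@]2(C)CC=C3CCC(C)(C)C[C@H]3[C@H]2C1=O | intermediate
7 | (1R,2S,5R)-menthol | C[C@@H]1CC[C@H]([C@@H](C1)O)C(C)C | starting material
8 | cis-hemiester (C7 acid, C18 menthyl ester, H17 α, C10=C11) | OC(=O)[C@@]2(C)CC=C3CCC(C)(C)C[C@H]3[C@H]2C(=O)O[C@@H]1C[C@H](C)CC[C@H]1C(C)C | intermediate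
9 | trans-hemiester (C17 epimer of 8, H17 β) | OC(=O)[C@@]2(C)CC=C3CCC(C)(C)C[C@H]3[C@@H]2C(=O)O[C@@H]1C[C@H](C)CC[C@H]1C(C)C | intermediate
10 | cyclopropane (β-CH2 across C10–C11) | OC(=O)[C@@]2(C)C[C@H]4C[C@]43CCC(C)(C)C[C@H]3[C@@H]2C(=O)O[C@@H]1C[C@H](C)CC[C@H]1C(C)C | intermediate
11 | saturated hemiester (11β-methyl, trans-decalin) | OC(=O)[C@@]2(C)CC[C@]3(C)CCC(C)(C)C[C@H]3[C@@H]2C(=O)O[C@@H]1C[C@H](C)CC[C@H]1C(C)C | intermediate
12 | propyne | CC#C | starting material
13 | acid chloride of 11 (C7 COCl) | ClC(=O)[C@@]2(C)CC[C@]3(C)CCC(C)(C)C[C@H]3[C@@H]2C(=O)O[C@@H]1C[C@H](C)CC[C@H]1C(C)C | intermediate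
14 | ynone (C7 ketone, prop-1-ynyl) | CC#CC(=O)[C@@]2(C)CC[C@]3(C)CCC(C)(C)C[C@H]3[C@@H]2C(=O)O[C@@H]1C[C@H](C)CC[C@H]1C(C)C | intermediate
15 | propargylic alcohol (7S) | CC#C[C@@H](O)[C@@]2(C)CC[C@]3(C)CCC(C)(C)C[C@H]3[C@@H]2C(=O)O[C@@H]1C[C@H](C)CC[C@H]1C(C)C | intermediate
16 | C7 triethylsilyl ether of 15 | CC#C[C@@H](O[Si](CC)(CC)CC)[C@@]2(C)CC[C@]3(C)CCC(C)(C)C[C@H]3[C@@H]2C(=O)O[C@@H]1C[C@H](C)CC[C@H]1C(C)C | intermediate
17 | primary alcohol (C18 CH2OH) | CC#C[C@@H](O[Si](CC)(CC)CC)[C@@]2(C)CC[C@]3(C)CCC(C)(C)C[C@H]3[C@@H]2CO | intermediate
18 | aldehyde (C18 CHO) | CC#C[C@@H](O[Si](CC)(CC)CC)[C@@]2(C)CC[C@]3(C)CCC(C)(C)C[C@H]3[C@@H]2C=O | intermediate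
19 | terminal olefin (C18=C19) | CC#C[C@@H](O[Si](CC)(CC)CC)[C@@]2(C)CC[C@]3(C)CCC(C)(C)C[C@H]3[C@@H]2C=C | intermediate
20 | but-2-yn-1-ol | CC#CCO | starting material
21 | but-2-yn-1-yl diethyl phosphate | CC#CCOP(=O)(OCC)OCC | intermediate
22 | B-alkyl-9-borabicyclo[3.3.1]nonane (boron on C19) | CC#C[C@@H](O[Si](CC)(CC)CC)[C@@]2(C)CC[C@]3(C)CCC(C)(C)C[C@H]3[C@@H]2CCB4C5CCCC4CCC5 | intermediate
23 | allenyne | CC#C[C@@H](O[Si](CC)(CC)CC)[C@@]2(C)CC[C@]3(C)CCC(C)(C)C[C@H]3[C@@H]2CCC(C)=C=C | intermediate
24 | tetracyclic dienone (C7 silyl ether) | C/C1=C2\CC(=O)C(C)=C2[C@@H](O[Si](CC)(CC)CC)[C@@]3(C)CC[C@]4(C)CCC(C)(C)C[C@H]4[C@@H]3CC1 | intermediate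
25 | dienol (4R, C7 silyl ether) | C/C1=C2\C[C@@H](O)C(C)=C2[C@@H](O[Si](CC)(CC)CC)[C@@]3(C)CC[C@]4(C)CCC(C)(C)C[C@H]4[C@@H]3CC1 | intermediate
26 | dienediol | C/C1=C2\C[C@@H](O)C(C)=C2[C@@H](O)[C@@]3(C)CC[C@]4(C)CCC(C)(C)C[C@H]4[C@@H]3CC1 | intermediate
27 | target diol CNP0213887.1 | C/C1=C2\C[C@@H](O)[C@H](C)[C@@H]2[C@@H](O)[C@@]2(C)CC[C@]3(C)CCC(C)(C)C[C@H]3[C@@H]2CC1 | target

## Step count and least certain steps

Total step count: 19. Longest linear sequence: 18 steps (1 → 27 through steps 1–13 and 15–19); step 14 is a one-step side branch.

Step 3 (key step). Regiocontrol may be lost in the cycloaddition: the alkyl groups on C16 and C11 polarise the diene in opposite senses, so bonding of the methyl-bearing carbon to C16 can compete, and some exo addition is possible; the isomers would then travel into the resolution. Fallback: it sets out from 4 and returns at 6. Maleic anhydride, which poses no regiochemical question, is added to 4 to give the all-cis nor-methyl anhydride F1. KOtBu opens F1 at the less hindered C7 carbonyl (C8 is now a methine beside a methylene, while C17 sits beside the ring-fusion methine) to give the C7 tert-butyl hemiester F2. LiN(i-Pr)2 (2.2 equiv) forms the carboxylate ester-enolate dianion and MeI alkylates C8 from the α face, anti to the neighbouring C18 carboxylate, giving the methylated hemiester F3. CF3CO2H cleaves the tert-butyl ester to the cis-diacid F4, and Ac2O closes it to racemic 6, which enters step 4.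

Step 16. Closure of the eight-membered ring at the rhodacycle stage may be slow, so that intermolecular oligomerisation, or cycloisomerisation by β-hydride elimination to a cross-conjugated triene, overtakes CO insertion. Fallback: it sets out from 19 and returns at 24, and uses a sulfonyl-substituted allene, the allene class for which this cycloaddition is documented to close eight-membered rings. Hydroboration of 19 with 9-borabicyclo[3.3.1]nonane and oxidation (NaOH, H2O2) gives the primary alcohol F5, and I2, PPh3 and imidazole convert it into the iodide F6. Alkylation of dilithiated prop-2-yn-1-ol (n-BuLi, THF–DMPU) with F6 gives the propargylic alcohol F7. PhSCl and Et3N at −78 °C form the sulfenate, which rearranges ([2,3]-sigmatropic shift) to the allenyl sulfoxide F8, and 3-chloroperbenzoic acid oxidises it to the allenyl sulfone F9. Cyclocarbonylation with [RhCl(CO)(Ph2P(CH2)3PPh2)]2 under CO in toluene at reflux gives the sulfonyl dienone F10. Me2CuLi replaces the sulfonyl group on C1 by methyl through 1,6-addition and loss of sulfinate, giving 24.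

Step 19. Site selectivity may be lost: C1=C2 is homoallylic to both hydroxyls and may be hydrogenated beside or after C5=C6 (over-reduction of the diene). Fallback: it sets out from 24 and returns at 27, and moves the hydrogenation to the ketone level, where no C4 hydroxyl exists, only the C7 hydroxyl directs, and C1=C2 is the electron-poor terminus of a dienone. Bu4NF converts 24 into the hydroxy dienone F11. Hydrogenation with [Ir(cod)(PCy3)(py)]PF6 under direction of the allylic C7 hydroxyl adds hydrogen syn to C5=C6 from the face of O7, giving the hydroxy ketone F12. LiBH(s-Bu)3 at −78 °C attacks the C4 ketone from the open β face (the α face carries the C5 methyl and C7), giving the 4-epi diol F13. Mitsunobu inversion at the less hindered C4 hydroxyl (4-nitrobenzoic acid, PPh3, diisopropyl azodicarboxylate) gives the 4-nitrobenzoate F14, and K2CO3 in MeOH releases 27.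

Step 6. Methylene transfer to the hindered trisubstituted olefin may be incomplete, because the zinc reagent is tied up by the carboxylate and the ester, and β-face selectivity may erode with it. Fallback: it sets out from 9 and returns at 10. Dibromocarbene (CHBr3, 50% aq. NaOH, BnEt3NCl) is a free, strongly electrophilic carbene that needs no coordination and should add from the less hindered β face to give the dibromocyclopropane F15. Bu3SnH with 2,2′-azobis(isobutyronitrile) in toluene at 80 °C removes both bromines to give 10.

Step 4. The two diastereomeric hemiesters may fail to separate by crystallisation. Fallback: it sets out from 6 and returns at 8. The enantiomers of 6 are separated by preparative chromatography on a chiral stationary phase, and the enantiopure anhydride is opened with lithium menthoxide exactly as in step 4, so that 8 is the only hemiester formed; no new compound arises.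

## Further compounds

F1 | step 3 | all-cis 8,8-dimethyl-3a,4,6,7,8,9,9a,9b-octahydronaphtho[1,2-c]furan-1,3-dione (racemic, one enantiomer drawn) | O1C(=O)[C@H]2CC=C3CCC(C)(C)C[C@H]3[C@H]2C1=O
F2 | step 3 | C7 tert-butyl hemiester of the nor-methyl cis-diacid (C18 acid) | CC(C)(C)OC(=O)[C@H]2CC=C3CCC(C)(C)C[C@H]3[C@H]2C(O)=O
F3 | step 3 | C8-methylated tert-butyl hemiester (8-methyl α) | CC(C)(C)OC(=O)[C@@]2(C)CC=C3CCC(C)(C)C[C@H]3[C@H]2C(O)=O
F4 | step 3 | cis-diacid corresponding to 6 | OC(=O)[C@@]2(C)CC=C3CCC(C)(C)C[C@H]3[C@H]2C(O)=O
F5 | step 16 | primary alcohol (C19 CH2OH) | CC#C[C@@H](O[Si](CC)(CC)CC)[C@@]2(C)CC[C@]3(C)CCC(C)(C)C[C@H]3[C@@H]2CCO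
F6 | step 16 | primary iodide (C19 CH2I) | CC#C[C@@H](O[Si](CC)(CC)CC)[C@@]2(C)CC[C@]3(C)CCC(C)(C)C[C@H]3[C@@H]2CCI
F7 | step 16 | propargylic alcohol (C19–C1≡C2–C3H2OH) | CC#C[C@@H](O[Si](CC)(CC)CC)[C@@]2(C)CC[C@]3(C)CCC(C)(C)C[C@H]3[C@@H]2CCC#CCO
F8 | step 16 | allenyl sulfoxide (C1 phenylsulfinyl, mixture at sulfur) | CC#C[C@@H](O[Si](CC)(CC)CC)[C@@]2(C)CC[C@]3(C)CCC(C)(C)C[C@H]3[C@@H]2CCC(=C=C)S(=O)c4ccccc4
F9 | step 16 | allenyl sulfone (C1 phenylsulfonyl) | CC#C[C@@H](O[Si](CC)(CC)CC)[C@@]2(C)CC[C@]3(C)CCC(C)(C)C[C@H]3[C@@H]2CCC(=C=C)S(=O)(=O)c4ccccc4
F10 | step 16 | sulfonyl dienone (phenylsulfonyl on C1 in place of methyl) | O=S(=O)(c5ccccc5)/C1=C2\CC(=O)C(C)=C2[C@@H](O[Si](CC)(CC)CC)[C@@]3(C)CC[C@]4(C)CCC(C)(C)C[C@H]4[C@@H]3CC1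
F11 | step 19 | hydroxy dienone (free C7 hydroxyl) | C/C1=C2\CC(=O)C(C)=C2[C@@H](O)[C@@]3(C)CC[C@]4(C)CCC(C)(C)C[C@H]4[C@@H]3CC1
F12 | step 19 | hydroxy ketone (C4 ketone, C5 and C6 set) | C/C1=C2\CC(=O)[C@H](C)[C@@H]2[C@@H](O)[C@@]3(C)CC[C@]4(C)CCC(C)(C)C[C@H]4[C@@H]3CC1
F13 | step 19 | 4-epi diol (4S) | C/C1=C2\C[C@H](O)[C@H](C)[C@@H]2[C@@H](O)[C@@]3(C)CC[C@]4(C)CCC(C)(C)C[C@H]4[C@@H]3CC1
F14 | step 19 | C4 4-nitrobenzoate of the target | C/C1=C2\C[C@@H](OC(=O)c5ccc(cc5)[N+](=O)[O-])[C@H](C)[C@@H]2[C@@H](O)[C@@]3(C)CC[C@]4(C)CCC(C)(C)C[C@H]4[C@@H]3CC1
F15 | step 6 | dibromocyclopropane (β-CBr2 across C10–C11) | OC(=O)[C@@]2(C)C[C@H]4C(Br)(Br)[C@]43CCC(C)(C)C[C@H]3[C@@H]2C(=O)O[C@@H]1C[C@H](C)CC[C@H]1C(C)C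
F0 | step 4 | none | none
A1 | alternative 1 | C4 tert-butyldimethylsilyl ether of the target | C/C1=C2\C[C@@H](O[Si](C)(C)C(C)(C)C)[C@H](C)[C@@H]2[C@@H](O)[C@@]2(C)CC[C@]3(C)CCC(C)(C)C[C@H]3[C@@H]2CC1
A2 | alternative 2 | rings A, C, D ketol with C15 ketone and two dioxolanes | O1CCOC12C[C@@H](O[Si](C)(C)C(C)(C)C)[C@H](C)[C@@H]2[C@@H](O)[C@@]2(C)CC[C@]4(C)CCC(C)(C)C(=O)[C@H]4[C@@H]2CCC5(C)OCCO5
A3 | alternative 3 | pentacyclic cyclobutene photoadduct | CC1=C2C[C@@H](O[Si](C)(C)C(C)(C)C)[C@H](C)[C@@]24C(=O)[C@@]2(C)CC[C@]3(C)CCC(C)(C)C[C@H]3[C@@H]2C[C@@H]14
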